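**Plan**

- Retrosynthesis: the three MOM acetals (O5, O7, O3') are cut first, then the C2–C1' bond (chromone 7 + arylboronic acid 12), then the C6–C1'' bond of the geranyl chain (iodochromone 4 + geranyl bromide 5), then C6–I.
- Forward: the benzopyranone bicycle is bought intact as 5,7-dihydroxychromone 1. 7-O-MOM protection, 5-OH-directed C6 iodination, 5-O-MOM protection and an arylzinc/Pd allylation install the E-geranyl chain. The B-ring boronic acid is made from 5-bromo-2-methoxyphenol in two steps.
- Enabling feature: the O1–C2=C3–C4=O vinylogous ester of the γ-pyranone ring (ring C) of 7, in which C2 is an unsubstituted β-carbon. A Rh(I)/chiral bisphosphine 1,4-arylation there turns the flat chromone into the flavanone and joins the two halves in one event.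
- Stereochemistry: C2 (S) is the only stereocentre and is set by the catalyst in the key step (aryl to the Re face of C2). The 2''E alkene is carried over unchanged from geranyl bromide. The final acid step touches neither.

Key step: step 7

Assumption: the (S)-antipode of the bisphosphine is taken to give the 2S product by analogy with the quadrant model of (S)-biaryl-bisphosphine aryl–rhodium complexes; if a first run shows the opposite sense, the (R)-ligand is used under otherwise identical conditions.

**Route**

Step 1
Reactants: 1 5,7-dihydroxy-4H-chromen-4-one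
Product: 2 5-hydroxy-7-(methoxymethoxy)-4H-chromen-4-one
Conditions: MOMCl (1.1 equiv), i-Pr2NEt (1.5 equiv), CH2Cl2/DMF, 0 °C → rt
Reagents that add atoms: chloromethyl methyl ether (MOMCl), COCCl
Why: Chemoselective MOM protection (Williamson-type O-alkylation), in which the acidic, non-chelated 7-OH should react while the 5-OH stays locked in its hydrogen bond to the C4 carbonyl.

Step 2
Reactants: 2 5-hydroxy-7-(methoxymethoxy)-4H-chromen-4-one
Product: 3 5-hydroxy-6-iodo-7-(methoxymethoxy)-4H-chromen-4-one
Conditions: BnMe3N·ICl2 (1.05 equiv), CaCO3 (1.5 equiv), CH2Cl2/MeOH (5:2), rt, dark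
Reagents that add atoms: benzyltrimethylammonium dichloroiodate, C[N+](C)(C)Cc1ccccc1.Cl[I-]Cl
Why: Electrophilic aromatic iodination, which with a free chelated 5-OH should go to C6 (ortho to the 5-OH and flanked by both oxygens) as known for 5-hydroxy-7-alkoxyflavones, while CaCO3 takes up the HCl and spares the acetal.

Step 3
Reactants: 3 5-hydroxy-6-iodo-7-(methoxymethoxy)-4H-chromen-4-one
Product: 4 6-iodo-5,7-bis(methoxymethoxy)-4H-chromen-4-one
Conditions: NaH (1.3 equiv), MOMCl (1.5 equiv), DMF, 0 °C → rt
Reagents that add atoms: chloromethyl methyl ether (MOMCl), COCCl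
Why: Williamson etherification of the hindered, hydrogen-bonded 5-OH through its sodium phenoxide, which removes the acidic proton before the organozinc step and blocks an acac-like O5/O4 chelate of rhodium in the key step.

Step 4
Reactants: 4 6-iodo-5,7-bis(methoxymethoxy)-4H-chromen-4-one; 5 geranyl bromide [(2E)-1-bromo-3,7-dimethylocta-2,6-diene]
Product: 7 6-[(2E)-3,7-dimethylocta-2,6-dien-1-yl]-5,7-bis(methoxymethoxy)-4H-chromen-4-one, via arylzinc iodide 6 (not isolated)
Conditions: Zn dust (activated, 2 equiv), LiCl (1.5 equiv), THF, 40 °C; solution decanted from excess Zn; then 5 (1.2 equiv), Pd(PPh3)4 (5 mol%), THF, 0 °C → rt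
Reagents that add atoms: none
Why: LiCl-promoted zinc insertion into the aryl iodide (helped by the two ortho acetal oxygens) should give an arylzinc that does not add to the pyranone, and a Negishi-type allyl–aryl coupling through a syn-π-geranylpalladium intermediate then joins C6 to the unsubstituted allyl terminus with retention of the E-alkene, the excess zinc being removed first so that no geranylzinc can form.

Step 5
Reactants: 8 5-bromo-2-methoxyphenol
Product: 9 4-bromo-1-methoxy-2-(methoxymethoxy)benzene
Conditions: MOMCl (1.3 equiv), i-Pr2NEt (1.8 equiv), CH2Cl2, 0 °C → rt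
Reagents that add atoms: chloromethyl methyl ether (MOMCl), COCCl
Why: Routine MOM protection of an unhindered phenol, chosen so that all three phenols of the target are released in one final operation.

Step 6
Reactants: 9 4-bromo-1-methoxy-2-(methoxymethoxy)benzene
Product: 12 [4-methoxy-3-(methoxymethoxy)phenyl]boronic acid, via aryllithium 10 (not isolated), via lithium aryltriisopropoxyborate 11 (not isolated)
Conditions: n-BuLi (1.05 equiv), THF, −78 °C; B(Oi-Pr)3 (1.5 equiv), −78 °C → rt; aq. HCl (1 M) to pH 5–6, 0 °C
Reagents that add atoms: triisopropyl borate, CC(C)OB(OC(C)C)OC(C)C; water, O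
Why: Lithiation–borylation, in which bromine–lithium exchange at −78 °C should outrun ortho-lithiation next to the acetal, the aryllithium is trapped as the borate complex, and mild hydrolysis gives the boronic acid with the MOM ether intact.

Step 7
Reactants: 7 6-[(2E)-3,7-dimethylocta-2,6-dien-1-yl]-5,7-bis(methoxymethoxy)-4H-chromen-4-one; 12 [4-methoxy-3-(methoxymethoxy)phenyl]boronic acid
Product: 13 (2S)-6-[(2E)-3,7-dimethylocta-2,6-dien-1-yl]-2-[4-methoxy-3-(methoxymethoxy)phenyl]-5,7-bis(methoxymethoxy)-2,3-dihydro-4H-chromen-4-one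
Conditions: [RhCl(C2H4)2]2 (2.5 mol%), (S)-MeO-F12-BIPHEP [(S)-2,2'-bis{bis(3,4,5-trifluorophenyl)phosphino}-6,6'-dimethoxybiphenyl] (5.5 mol%), 12 (3 equiv), aq. KOH (0.2 equiv), toluene/H2O (10:1), 25–35 °C
Reagents that add atoms: none
Why: Hayashi–Miyaura rhodium-catalysed asymmetric 1,4-addition, a reaction type known for chromones as a route to flavanones: transmetalation of 12 to the Rh(I)–OH complex gives an aryl–rhodium species, the C2=C3 bond of 7 coordinates, the aryl group migrates to C2 (the β-carbon of the O1–C2=C3–C4=O vinylogous ester) to give an oxa-π-allyl rhodium enolate, and protonolysis by water releases 13 and regenerates Rh–OH. No ring is closed; the planar pyranone becomes the 2,3-dihydro ring and the two fragments are joined in the same event. The only stereocentre, C2, is set by the C2-symmetric bisphosphine, whose quadrant blocking should direct the aryl group to the Re face of C2 (2S). The step needs 1,4- over 1,2-selectivity and no second arylation of the product ketone, which the electron-poor ligand (fast insertion) and the flanking 5-OMOM group (shielded carbonyl, no O,O-chelate) should secure. It also needs the product to resist base-induced ring opening to the 2'-hydroxychalcone, which would racemise C2; a substoichiometric amount of hydroxide in a biphasic medium near room temperature should keep this path closed. The trisubstituted alkenes of the geranyl chain are not acceptors for aryl–rhodium, and the excess of 12 compensates protodeboronation.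

Step 8
Reactants: 13 (2S)-6-[(2E)-3,7-dimethylocta-2,6-dien-1-yl]-2-[4-methoxy-3-(methoxymethoxy)phenyl]-5,7-bis(methoxymethoxy)-2,3-dihydro-4H-chromen-4-one
Product: 14 (2S)-6-[(2E)-3,7-dimethylocta-2,6-dien-1-yl]-5,7-dihydroxy-2-(3-hydroxy-4-methoxyphenyl)-2,3-dihydro-4H-chromen-4-one
Conditions: aq. HCl (3 M)/MeOH/THF (1:5:1), 40 °C
Reagents that add atoms: none
Why: Acid-catalysed acetal methanolysis (MOM cleavage) should release the three phenols under conditions routinely used for MOM ethers of prenylated flavanones, at which the isolated trisubstituted alkenes should not be protonated and C2 should not epimerise because ring opening needs a phenoxide leaving group.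

**Compound list**

1 | 5,7-dihydroxy-4H-chromen-4-one | O=c1ccoc2cc(O)cc(O)c12 | starting material
2 | 5-hydroxy-7-(methoxymethoxy)-4H-chromen-4-one | O=c1ccoc2cc(OCOC)cc(O)c12 | intermediate
3 | 5-hydroxy-6-iodo-7-(methoxymethoxy)-4H-chromen-4-one | O=c1ccoc2cc(OCOC)c(I)c(O)c12 | intermediate
4 | 6-iodo-5,7-bis(methoxymethoxy)-4H-chromen-4-one | O=c1ccoc2cc(OCOC)c(I)c(OCOC)c12 | intermediate
5 | geranyl bromide, (2E)-1-bromo-3,7-dimethylocta-2,6-diene | CC(C)=CCC/C(C)=C/CBr | starting material
6 | [5,7-bis(methoxymethoxy)-4-oxo-4H-chromen-6-yl]zinc iodide | O=c1ccoc2cc(OCOC)c([Zn]I)c(OCOC)c12 | intermediate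
7 | 6-[(2E)-3,7-dimethylocta-2,6-dien-1-yl]-5,7-bis(methoxymethoxy)-4H-chromen-4-one | O=c1ccoc2cc(OCOC)c(C/C=C(\C)CCC=C(C)C)c(OCOC)c12 | intermediate
8 | 5-bromo-2-methoxyphenol | COc1ccc(Br)cc1O | starting material
9 | 4-bromo-1-methoxy-2-(methoxymethoxy)benzene | COCOc1cc(Br)ccc1OC | intermediate
10 | [4-methoxy-3-(methoxymethoxy)phenyl]lithium | COCOc1cc([Li])ccc1OC | intermediate
11 | lithium triisopropoxy[4-methoxy-3-(methoxymethoxy)phenyl]borate | [Li+].COCOc1cc([B-](OC(C)C)(OC(C)C)OC(C)C)ccc1OC | intermediate
12 | [4-methoxy-3-(methoxymethoxy)phenyl]boronic acid | COCOc1cc(B(O)O)ccc1OC | intermediate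
13 | (2S)-6-[(2E)-3,7-dimethylocta-2,6-dien-1-yl]-2-[4-methoxy-3-(methoxymethoxy)phenyl]-5,7-bis(methoxymethoxy)-2,3-dihydro-4H-chromen-4-one | COc1ccc([C@@H]2CC(=O)c3c(cc(OCOC)c(C/C=C(\C)CCC=C(C)C)c3OCOC)O2)cc1OCOC | intermediate
14 | (2S)-6-[(2E)-3,7-dimethylocta-2,6-dien-1-yl]-5,7-dihydroxy-2-(3-hydroxy-4-methoxyphenyl)-2,3-dihydro-4H-chromen-4-one | COc1ccc([C@@H]2CC(=O)c3c(cc(O)c(C/C=C(\C)CCC=C(C)C)c3O)O2)cc1O | target

**Step count and risks**

Total step count: 8. Longest linear sequence: 6 (steps 1, 2, 3, 4, 7, 8).

Steps most likely to fail: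

Step 4. Zinc insertion into the electron-rich, doubly ortho-substituted aryl iodide may be incomplete, the arylzinc may be protonated to the de-iodo chromone, or alkene geometry and linear selectivity may erode at the π-allylpalladium stage. The fallback avoids the organometallic altogether and uses a phloroglucinol-type C-alkylation. It sets out from 1: with 5 and DBU (1.1 equiv) in THF at 0 °C → rt, C6 (the carbon between the two phenolic oxygens, the central carbon of a vinylogous β-diketone) should be alkylated by SN2 on the primary allylic bromide with the E-alkene retained, giving 6-[(2E)-3,7-dimethylocta-2,6-dien-1-yl]-5,7-dihydroxy-4H-chromen-4-one F1. The 7-O-geranyl ether and the C8 isomer would be removed by chromatography. NaH/MOMCl (2.6 equiv each) in DMF then converts F1 into 7, where the route is rejoined.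

Step 7. Carbometalation of the electron-rich pyranone with its peri 5-OMOM and ortho-flanked 6-geranyl groups may be so slow that protodeboronation outruns addition, or facial selectivity may be insufficient. The fallback is a stoichiometric organomagnesium/copper addition followed by resolution. It sets out from 7 and 9: 9 with Mg turnings in THF gives [4-methoxy-3-(methoxymethoxy)phenyl]magnesium bromide F2, which under CuBr·SMe2 catalysis (10 mol%, THF, −40 → 0 °C, aq. NH4Cl work-up) should add 1,4 to 7 to give racemic 6-[(2E)-3,7-dimethylocta-2,6-dien-1-yl]-2-[4-methoxy-3-(methoxymethoxy)phenyl]-5,7-bis(methoxymethoxy)-2,3-dihydro-4H-chromen-4-one F3. Preparative HPLC on an amylose carbamate chiral phase separates 13, where the route is rejoined, from the (2R)-antipode F4.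

Step 8. While the slower, non-chelated acetals are still being cleaved, acid may promote cyclisation of the geranyl chain onto the flanking 5- or 7-hydroxyl (chroman formation) or hydrochlorination of the alkenes. The fallback replaces acetal protection by silyl protection so that the last step is a fluoride cleavage. It sets out from 1 by way of F1 (made as in the first fallback). TBSOTf/2,6-lutidine in CH2Cl2 at 0 °C should give 5,7-bis(tert-butyldimethylsilyloxy)-6-[(2E)-3,7-dimethylocta-2,6-dien-1-yl]-4H-chromen-4-one F5. In parallel, 8 with TBSCl/imidazole in DMF gives (5-bromo-2-methoxyphenoxy)(tert-butyl)dimethylsilane F6, and Miyaura borylation (B2pin2, PdCl2(dppf), KOAc, dioxane, 80 °C) gives tert-butyl[2-methoxy-5-(4,4,5,5-tetramethyl-1,3,2-dioxaborolan-2-yl)phenoxy]dimethylsilane F7. The rhodium step of the main route (same catalyst, aq. K3PO4 in place of KOH) then joins F5 and F7 to (2S)-5,7-bis(tert-butyldimethylsilyloxy)-2-[3-(tert-butyldimethylsilyloxy)-4-methoxyphenyl]-6-[(2E)-3,7-dimethylocta-2,6-dien-1-yl]-2,3-dihydro-4H-chromen-4-one F8. HF·pyridine in THF at 0 °C → rt removes the three silyl groups and rejoins the route at 14.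

Further compounds
F1 | step 4 | 6-[(2E)-3,7-dimethylocta-2,6-dien-1-yl]-5,7-dihydroxy-4H-chromen-4-one | O=c1ccoc2cc(O)c(C/C=C(\C)CCC=C(C)C)c(O)c12
F2 | step 7 | [4-methoxy-3-(methoxymethoxy)phenyl]magnesium bromide | COCOc1cc([Mg]Br)ccc1OC
F3 | step 7 | racemic 6-[(2E)-3,7-dimethylocta-2,6-dien-1-yl]-2-[4-methoxy-3-(methoxymethoxy)phenyl]-5,7-bis(methoxymethoxy)-2,3-dihydro-4H-chromen-4-one | COc1ccc(C2CC(=O)c3c(cc(OCOC)c(C/C=C(\C)CCC=C(C)C)c3OCOC)O2)cc1OCOC
F4 | step 7 | (2R)-6-[(2E)-3,7-dimethylocta-2,6-dien-1-yl]-2-[4-methoxy-3-(methoxymethoxy)phenyl]-5,7-bis(methoxymethoxy)-2,3-dihydro-4H-chromen-4-one | COc1ccc([C@H]2CC(=O)c3c(cc(OCOC)c(C/C=C(\C)CCC=C(C)C)c3OCOC)O2)cc1OCOC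
F5 | step 8 | 5,7-bis(tert-butyldimethylsilyloxy)-6-[(2E)-3,7-dimethylocta-2,6-dien-1-yl]-4H-chromen-4-one | O=c1ccoc2cc(O[Si](C)(C)C(C)(C)C)c(C/C=C(\C)CCC=C(C)C)c(O[Si](C)(C)C(C)(C)C)c12
F6 | step 8 | (5-bromo-2-methoxyphenoxy)(tert-butyl)dimethylsilane | COc1ccc(Br)cc1O[Si](C)(C)C(C)(C)C
F7 | step 8 | tert-butyl[2-methoxy-5-(4,4,5,5-tetramethyl-1,3,2-dioxaborolan-2-yl)phenoxy]dimethylsilane | COc1ccc(B2OC(C)(C)C(C)(C)O2)cc1O[Si](C)(C)C(C)(C)C
F8 | step 8 | (2S)-5,7-bis(tert-butyldimethylsilyloxy)-2-[3-(tert-butyldimethylsilyloxy)-4-methoxyphenyl]-6-[(2E)-3,7-dimethylocta-2,6-dien-1-yl]-2,3-dihydro-4H-chromen-4-one | COc1ccc([C@@H]2CC(=O)c3c(cc(O[Si](C)(C)C(C)(C)C)c(C/C=C(\C)CCC=C(C)C)c3O[Si](C)(C)C(C)(C)C)O2)cc1O[Si](C)(C)C(C)(C)C
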